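**Strategy.** Locants follow 3,7-dioxabicyclo[3.3.0]octane (C1 carbinol, C2/C6 aryl-bearing). The oxolane O7–C8–C1–C5–C6 is grown from an oxirane. Zerovalent palladium opens the enantiopure aryl vinyl oxirane 3 (O7, C6, C5) to a π-allyl alkoxide. O7 adds to the CH2 terminus (C8) of the α-siloxy enone 6, and the enolate carbon (C1) closes onto C5. This single ring expansion inserts C8–C1 between O7 and C5, installs the oxygenated quaternary C1 with its C2 aroyl arm, and sets C1 and C5 relative to C6. The second oxolane is then closed by SN2 etherification (O3–C4), which alone can deliver the trans ring fusion.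

Key step: step 5

Remark: the descriptors of the given structure, (1S,2R,5S,6R), put 1-OH and 5-H on opposite faces, so the bicycle is trans-fused; no ring is therefore closed at C1 or C5 under thermodynamic control, and the second ring is formed by a kinetic SN2 closure.

Step 1
Reactants: 1 (E)-3-(3,4-dimethoxyphenyl)prop-2-enal
Product: 2 (2R,3S)-3-(3,4-dimethoxyphenyl)oxirane-2-carbaldehyde
Conditions: H2O2 (35% aq), (R)-2-{bis[3,5-bis(trifluoromethyl)phenyl](trimethylsilyloxy)methyl}pyrrolidine (10 mol %), CH2Cl2, 0 → 23 °C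
Reagents that add atoms: hydrogen peroxide, OO
Why: Organocatalytic iminium/enamine (Weitz–Scheffer-type) epoxidation of an enal, in which the diarylprolinol silyl ether shields one face of the E-iminium ion so that hydroperoxide adds to the β-carbon from the open face and the enamine closes the trans-oxirane, which should give the (2R,3S) isomer.

Step 2
Reactants: 2 (2R,3S)-3-(3,4-dimethoxyphenyl)oxirane-2-carbaldehyde
Product: 3 (2S,3S)-2-(3,4-dimethoxyphenyl)-3-ethenyloxirane (trans)
Conditions: Ph3PCH3Br, KN(SiMe3)2, THF, −78 → 0 °C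
Reagents that add atoms: methyltriphenylphosphonium bromide, C[P+](c1ccccc1)(c1ccccc1)c1ccccc1.[Br-]
Why: Wittig methylenation with a non-stabilised ylide at low temperature should leave the oxirane and both stereocentres untouched (the descriptor of the former aldehyde-bearing carbon changes only through the priority switch).

Step 3
Reactants: 4 1-(3,4-dimethoxyphenyl)propan-1-one
Product: 5 1-(3,4-dimethoxyphenyl)propane-1,2-dione
Conditions: SeO2, 1,4-dioxane/H2O, 100 °C
Reagents that add atoms: selenium dioxide, O=[Se]=O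
Why: Riley oxidation of the activated α-methylene of an aryl ketone should give the 1,2-dione; no stereocentre is formed.

Step 4
Reactants: 5 1-(3,4-dimethoxyphenyl)propane-1,2-dione
Product: 6 2-[(tert-butyldimethylsilyl)oxy]-1-(3,4-dimethoxyphenyl)prop-2-en-1-one
Conditions: TBSOTf, Et3N, CH2Cl2, 0 °C
Reagents that add atoms: tert-butyldimethylsilyl trifluoromethanesulfonate, CC(C)(C)[Si](C)(C)OS(=O)(=O)C(F)(F)F
Why: Soft enolisation with O-silylation (silyl enol ether formation) can occur only toward the methyl group, the sole enolisable position, so a single α-siloxy enone without acidic hydrogens should result.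

Step 5
Reactants: 3 (2S,3S)-2-(3,4-dimethoxyphenyl)-3-ethenyloxirane; 6 2-[(tert-butyldimethylsilyl)oxy]-1-(3,4-dimethoxyphenyl)prop-2-en-1-one
Product: 7 [(3S,4S,5R)-3-[(tert-butyldimethylsilyl)oxy]-5-(3,4-dimethoxyphenyl)-4-ethenyloxolan-3-yl](3,4-dimethoxyphenyl)methanone
Conditions: Pd2(dba)3·CHCl3 (2.5 mol %), PPh3 (12 mol %), THF, 0 → 23 °C
Reagents that add atoms: none
Why: Zerovalent palladium ionises the allylic C–O bond of 3 with inversion to a zwitterionic π-allyl complex of divalent palladium carrying the alkoxide, the alkoxide adds to the unsubstituted β-carbon of 6 (oxa-Michael), and the resulting α-siloxy aryl-ketone enolate alkylates the substituted allyl terminus anti to the metal (Tsuji–Trost), releasing the catalyst. The closest known reaction type is the palladium-catalysed formal [3+2] cycloaddition (ring expansion) of vinyl oxiranes with Michael acceptors, enones included. The oxolane closes by a 5-exo allylic C-alkylation, so the three oxirane atoms are kept and two carbons are inserted between the oxygen and the allylic carbon. The aryl-bearing carbinol carbon is not involved and keeps the configuration of 3; the vinyl-bearing carbon forms with net retention (double inversion), and π–σ–π equilibration in any case favours the 4,5-trans closure; the quaternary carbon is set by the enolate face, the closure that turns the bulky aroyl-enolate terminus away from the allyl–palladium unit placing the siloxy group cis to vinyl. The step needs O-conjugate addition to outrun isomerisation of the opened oxirane and silyl transfer, and branched C- over O-alkylation; the unhindered CH2 terminus and lack of acidic hydrogens in 6, the bulky tert-butyldimethylsilyl group and the five- over seven-membered ring preference should secure this.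

Step 6
Reactants: 7 [(3S,4S,5R)-3-[(tert-butyldimethylsilyl)oxy]-5-(3,4-dimethoxyphenyl)-4-ethenyloxolan-3-yl](3,4-dimethoxyphenyl)methanone
Product: 9 (R)-[(3S,4S,5R)-3-[(tert-butyldimethylsilyl)oxy]-5-(3,4-dimethoxyphenyl)-4-(hydroxymethyl)oxolan-3-yl](3,4-dimethoxyphenyl)methanol, via keto aldehyde 8 (not isolated)
Conditions: O3, CH2Cl2/MeOH 4:1, Sudan Red 7B, −78 °C; then NaBH4, −78 → 23 °C
Reagents that add atoms: ozone, [O-][O+]=O
Why: Ozonolysis with reductive work-up should consume the terminal alkene before the dimethoxyphenyl rings (indicator end point), after which NaBH4 reduces aldehyde 8 and the aryl ketone, hydride adding in the polar Felkin–Anh sense (anti to the non-chelating C–OSi bond and past the ring CH2 instead of the branched ring carbon) to set the (R)-carbinol.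

Step 7
Reactants: 9 (R)-[(3S,4S,5R)-3-[(tert-butyldimethylsilyl)oxy]-5-(3,4-dimethoxyphenyl)-4-(hydroxymethyl)oxolan-3-yl](3,4-dimethoxyphenyl)methanol
Product: 11 tert-butyl{[(1S,2R,5S,6R)-2,6-bis(3,4-dimethoxyphenyl)-3,7-dioxabicyclo[3.3.0]octan-1-yl]oxy}dimethylsilane, via primary triflate 10 (not isolated)
Conditions: Tf2O (1.05 equiv), 2,6-di-tert-butyl-4-methylpyridine (3 equiv), CH2Cl2, −78 → 0 °C
Reagents that add atoms: none
Why: Intramolecular Williamson-type etherification in which the primary alcohol is triflated selectively at −78 °C and displaced 5-exo-tet by the neighbouring benzylic hydroxyl, so no stereocentre is touched and the trans ring fusion follows from the anti arrangement of the two arms fixed in step 5, while the silyl ether blocks the tertiary oxygen (no oxetane) and the hindered base keeps the medium non-acidic so that the strained ring is trapped kinetically.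

Step 8
Reactants: 11 tert-butyl{[(1S,2R,5S,6R)-2,6-bis(3,4-dimethoxyphenyl)-3,7-dioxabicyclo[3.3.0]octan-1-yl]oxy}dimethylsilane
Product: 12 (1S,2R,5S,6R)-2,6-bis(3,4-dimethoxyphenyl)-3,7-dioxabicyclo[3.3.0]octan-1-ol
Conditions: Bu4NF, THF, 0 → 40 °C
Reagents that add atoms: none
Why: Fluoride-mediated Si–O cleavage (desilylation) under non-acidic conditions should free the tertiary alcohol without ionising the benzylic ether bonds of the strained bicycle; no stereocentre is affected.

**Compound list**

1 | (E)-3-(3,4-dimethoxyphenyl)prop-2-enal | COc1ccc(/C=C/C=O)cc1OC | starting material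
2 | (2R,3S)-3-(3,4-dimethoxyphenyl)oxirane-2-carbaldehyde | O=C[C@@H]1O[C@H]1c1ccc(OC)c(OC)c1 | intermediate
3 | (2S,3S)-2-(3,4-dimethoxyphenyl)-3-ethenyloxirane | C=C[C@@H]1O[C@H]1c1ccc(OC)c(OC)c1 | intermediate
4 | 1-(3,4-dimethoxyphenyl)propan-1-one | CCC(=O)c1ccc(OC)c(OC)c1 | starting material
5 | 1-(3,4-dimethoxyphenyl)propane-1,2-dione | CC(=O)C(=O)c1ccc(OC)c(OC)c1 | intermediate
6 | 2-[(tert-butyldimethylsilyl)oxy]-1-(3,4-dimethoxyphenyl)prop-2-en-1-one | C=C(O[Si](C)(C)C(C)(C)C)C(=O)c1ccc(OC)c(OC)c1 | intermediate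
7 | [(3S,4S,5R)-3-[(tert-butyldimethylsilyl)oxy]-5-(3,4-dimethoxyphenyl)-4-ethenyloxolan-3-yl](3,4-dimethoxyphenyl)methanone | COc1ccc(cc1OC)C(=O)[C@@]1(O[Si](C)(C)C(C)(C)C)CO[C@@H](c2ccc(OC)c(OC)c2)[C@@H]1C=C | intermediate
8 | (2R,3S,4S)-4-[(tert-butyldimethylsilyl)oxy]-4-(3,4-dimethoxybenzoyl)-2-(3,4-dimethoxyphenyl)oxolane-3-carbaldehyde | COc1ccc(cc1OC)C(=O)[C@@]1(O[Si](C)(C)C(C)(C)C)CO[C@@H](c2ccc(OC)c(OC)c2)[C@@H]1C=O | intermediate (not isolated)
9 | (R)-[(3S,4S,5R)-3-[(tert-butyldimethylsilyl)oxy]-5-(3,4-dimethoxyphenyl)-4-(hydroxymethyl)oxolan-3-yl](3,4-dimethoxyphenyl)methanol | COc1ccc(cc1OC)[C@@H](O)[C@@]1(O[Si](C)(C)C(C)(C)C)CO[C@@H](c2ccc(OC)c(OC)c2)[C@@H]1CO | intermediate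
10 | [(2R,3S,4S)-4-[(tert-butyldimethylsilyl)oxy]-2-(3,4-dimethoxyphenyl)-4-[(R)-(3,4-dimethoxyphenyl)(hydroxy)methyl]oxolan-3-yl]methyl trifluoromethanesulfonate | COc1ccc(cc1OC)[C@@H](O)[C@@]1(O[Si](C)(C)C(C)(C)C)CO[C@@H](c2ccc(OC)c(OC)c2)[C@@H]1COS(=O)(=O)C(F)(F)F | intermediate (not isolated)
11 | tert-butyl{[(1S,2R,5S,6R)-2,6-bis(3,4-dimethoxyphenyl)-3,7-dioxabicyclo[3.3.0]octan-1-yl]oxy}dimethylsilane | COc1ccc([C@H]2OC[C@H]3[C@H](c4ccc(OC)c(OC)c4)OC[C@]23O[Si](C)(C)C(C)(C)C)cc1OC | intermediate
12 | (1S,2R,5S,6R)-2,6-bis(3,4-dimethoxyphenyl)-3,7-dioxabicyclo[3.3.0]octan-1-ol | COc1ccc([C@H]2OC[C@H]3[C@H](c4ccc(OC)c(OC)c4)OC[C@]23O)cc1OC | target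

**Step count.** Total: 8 steps. Longest linear sequence: 6 steps (1 → 2 → 3 → 7 → 9 → 11 → 12; steps 1, 2, 5, 6, 7, 8).

**Steps most likely to fail**

Step 7. The 5-exo-tet displacement that closes the trans-fused ring is slowed by ring strain, so that triflation of the benzylic hydroxyl, its ionisation and elimination may compete. The fallback sets out from 9 and returns at 12. The silyl group is removed first (Bu4NF, THF) to give the triol F1. Its primary hydroxyl is sulfonylated selectively (2,4,6-triisopropylbenzenesulfonyl chloride, pyridine, 0 °C) to give the primary arenesulfonate F2. The vicinal diol of F2 is converted into its dibutylstannylene acetal (Bu2SnO, toluene, reflux) and heated with CsF in DMF. The tin template should deliver the less hindered benzylic oxygen to the CH2–sulfonate, giving 12 directly.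

Step 5. Conjugate addition of the palladium-bound alkoxide to the hindered, donor-substituted enone may be too slow, so that isomerisation of the opened oxirane or silyl transfer to the alkoxide takes over. The fallback sets out from 3 and returns at 7; it takes the aryl ketone out of the acceptor. 2,2-Dimethyl-1,3-dioxan-5-one is O-silylated (TBSOTf, Et3N, CH2Cl2) to the silyloxydioxin F3. Heating F3 in toluene should expel acetone by retro-[4+2] cleavage and give 2-[(tert-butyldimethylsilyl)oxy]prop-2-enal F4. This smaller, more electrophilic enal enters the same palladium-catalysed ring expansion with 3 (Pd2(dba)3·CHCl3, PPh3, THF) to give the oxolane aldehyde F5. Addition of 3,4-dimethoxyphenylmagnesium bromide (THF, −78 °C) gives the carbinol epimer mixture F6. Dess–Martin oxidation converges both epimers on 7.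

Step 6. Facial selectivity in the hydride addition to the aryl ketone may be poor, and ozone may attack the dimethoxyphenyl rings while both reductions are coupled in one pot. The fallback sets out from 7 and returns at 9. The ketone is reduced first under catalyst control with 2-methyl-CBS-oxazaborolidine, as the single enantiomer that leads to F7, and catecholborane (toluene, −78 °C; aryl acting as the large group), a Corey–Bakshi–Shibata reduction that should give the (R)-carbinol F7 with the vinyl group intact. The vinyl group is then cleaved with OsO4 (cat.)/NaIO4 (2,6-lutidine, dioxane/H2O) and the aldehyde reduced with NaBH4 to give 9.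

**Further compounds**

F1 | step 7 | (3S,4S,5R)-5-(3,4-dimethoxyphenyl)-3-[(R)-(3,4-dimethoxyphenyl)(hydroxy)methyl]-4-(hydroxymethyl)oxolan-3-ol | COc1ccc(cc1OC)[C@@H](O)[C@@]1(O)CO[C@@H](c2ccc(OC)c(OC)c2)[C@@H]1CO
F2 | step 7 | [(2R,3S,4S)-2-(3,4-dimethoxyphenyl)-4-[(R)-(3,4-dimethoxyphenyl)(hydroxy)methyl]-4-hydroxyoxolan-3-yl]methyl 2,4,6-tri(propan-2-yl)benzenesulfonate | COc1ccc(cc1OC)[C@@H](O)[C@@]1(O)CO[C@@H](c2ccc(OC)c(OC)c2)[C@@H]1COS(=O)(=O)c1c(C(C)C)cc(C(C)C)cc1C(C)C
F3 | step 5 | tert-butyl[(2,2-dimethyl-4H-1,3-dioxin-5-yl)oxy]dimethylsilane | CC1(C)OCC(O[Si](C)(C)C(C)(C)C)=CO1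
F4 | step 5 | 2-[(tert-butyldimethylsilyl)oxy]prop-2-enal | C=C(O[Si](C)(C)C(C)(C)C)C=O
F5 | step 5 | (3S,4S,5R)-3-[(tert-butyldimethylsilyl)oxy]-5-(3,4-dimethoxyphenyl)-4-ethenyloxolane-3-carbaldehyde | O=C[C@@]1(O[Si](C)(C)C(C)(C)C)CO[C@@H](c2ccc(OC)c(OC)c2)[C@@H]1C=C
F6 | step 5 | [(3S,4S,5R)-3-[(tert-butyldimethylsilyl)oxy]-5-(3,4-dimethoxyphenyl)-4-ethenyloxolan-3-yl](3,4-dimethoxyphenyl)methanol, both carbinol epimers | COc1ccc(cc1OC)C(O)[C@@]1(O[Si](C)(C)C(C)(C)C)CO[C@@H](c2ccc(OC)c(OC)c2)[C@@H]1C=C
F7 | step 6 | (R)-[(3S,4S,5R)-3-[(tert-butyldimethylsilyl)oxy]-5-(3,4-dimethoxyphenyl)-4-ethenyloxolan-3-yl](3,4-dimethoxyphenyl)methanol | COc1ccc(cc1OC)[C@@H](O)[C@@]1(O[Si](C)(C)C(C)(C)C)CO[C@@H](c2ccc(OC)c(OC)c2)[C@@H]1C=C
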